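## Retrosynthetic overview

- The strategy rests on ring A. The quaternary carbon of the 1,1-dimethylallyl group sits on C6 between the oxygens on C5 and C7. The fusion bond C4a=C8a is also the enol ether double bond of a 2-aryl-2,3-dihydropyran-4-one (ring C).
- Ring A is cut into C4a/C8a (ring C), C5/C8 (a diazoacetyl group on the pyranone) and C6/C7 (a siloxyalkyne that already carries the tert-alkyl group). A photo-Wolff/vinylketene-alkyne benzannulation joins the three.
- Ring C comes from cyclodehydration of a 6-aryl-6-hydroxy-2,4-dioxohexanoate, which is made by oxalate acylation of a beta-silyloxy methyl ketone.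
- C2, the only stereocentre, is set by enantioselective copper-catalysed conjugate borylation of the aryl enone, followed by C-B to C-O oxidation. That C-O bond is never broken afterwards.
- Ring order: B is bought, C is closed second, A is closed last.

Key step: step 13

Assumption: step 3 uses the antipode of the ferrocenyl diphosphine that sends boron to the Si face of the enone beta carbon. Both antipodes are sold, and the sense of induction is to be confirmed on the derived alcohol (Mosher esters) before material is carried on.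

Abbreviations: TBS = tert-butyldimethylsilyl, TES = triethylsilyl, TIPS = triisopropylsilyl. Flavanone numbering is used for ring A bonds and pyranone numbering for the monocyclic compounds.

## Route

Step 1
Reactants: 1 3,4-dihydroxybenzaldehyde
Product: 2 3,4-bis(TBS-oxy)benzaldehyde
Conditions: TBSCl (2.4 equiv), imidazole (5 equiv), DMF, 0 °C to rt
Reagents that add atoms: tert-butyldimethylsilyl chloride (TBSCl), CC(C)(C)[Si](C)(C)Cl
Why: Imidazole-promoted O-silylation masks both catechol hydroxyls as aryl TBS ethers, which tolerate ylide, amide base and mild acid and are removed by fluoride at the end.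

Step 2
Reactants: 2 3,4-bis(TBS-oxy)benzaldehyde, 3 1-(triphenylphosphoranylidene)propan-2-one
Product: 4 (E)-4-[3,4-bis(TBS-oxy)phenyl]but-3-en-2-one
Conditions: 3 (1.2 equiv), toluene, 90 °C
Reagents that add atoms: none
Why: Wittig olefination with a carbonyl-stabilised ylide needs no added base and is reliably (E)-selective with aromatic aldehydes.

Step 3
Reactants: 4 (E)-4-[3,4-bis(TBS-oxy)phenyl]but-3-en-2-one
Product: 5 (S)-4-[3,4-bis(TBS-oxy)phenyl]-4-(4,4,5,5-tetramethyl-1,3,2-dioxaborolan-2-yl)butan-2-one
Conditions: CuCl (3 mol %), NaOt-Bu (4 mol %), 1-[2-(diphenylphosphino)ferrocenyl]ethyldicyclohexylphosphine (Josiphos type, single antipode, 3 mol %), B2pin2 (1.1 equiv), MeOH (2 equiv), THF, rt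
Reagents that add atoms: bis(pinacolato)diboron (B2pin2), CC1(C)OB(OC1(C)C)B1OC(C)(C)C(C)(C)O1
Why: In this copper-catalysed enantioselective conjugate borylation the ligand-bound copper boryl adds to the enone, the chiral diphosphine steers boron to the Si face of C4 and so sets the (S) centre, and methanol protonates the enolate to turn the catalyst over.

Step 4
Reactants: 5 (S)-beta-boryl ketone
Product: 6 (S)-4-[3,4-bis(TBS-oxy)phenyl]-4-hydroxybutan-2-one
Conditions: NaBO3·4H2O (3 equiv), THF/H2O (1:1), 0 °C to rt, short contact; pH 7 buffer work-up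
Reagents that add atoms: sodium perborate tetrahydrate (NaBO3·4H2O), [Na+].[Na+].O[B-]1(O)OO[B-](O)(O)OO1
Why: Peroxide oxidation of a secondary boronic ester moves carbon from boron to oxygen with retention, so (S)-5 should give (S)-6, and perborate is mild enough for the beta-hydroxy ketone and the aryl silyl ethers.

Step 5
Reactants: 6 (S)-beta-hydroxy ketone
Product: 7 (S)-4-[3,4-bis(TBS-oxy)phenyl]-4-(triethylsilyloxy)butan-2-one
Conditions: TESCl (1.3 equiv), imidazole (2.5 equiv), CH2Cl2, 0 °C
Reagents that add atoms: triethylsilyl chloride (TESCl), CC[Si](Cl)(CC)CC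
Why: Mild O-silylation blocks retro-aldol and dehydration of the benzylic carbinol without touching its C-O bond, and installs a group far more acid-labile than the aryl TBS ethers.

Step 6
Reactants: 7 (S)-beta-(triethylsilyloxy) methyl ketone, 8 dimethyl oxalate
Product: 10 methyl (S)-6-[3,4-bis(TBS-oxy)phenyl]-2,4-dioxo-6-(triethylsilyloxy)hexanoate, via methyl-side lithium enolate 9 (not isolated)
Conditions: LiN(SiMe3)2 (1.1 equiv), THF, −78 °C; cannulate into 8 (2 equiv), THF, −78 to −40 °C; AcOH quench at −40 °C
Reagents that add atoms: none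
Why: In this crossed Claisen acylation the hindered amide base deprotonates the open methyl side at low temperature, the enolate meets an excess of the non-enolisable and very electrophilic oxalate, and the liberated methoxide converts the product into its diketonate, which blocks beta-elimination of the silyloxy group and leaves the stereocentre alone.

Step 7
Reactants: 10 (S)-6-aryl-6-(triethylsilyloxy)-2,4-dioxohexanoate
Product: 12 methyl (S)-2-[3,4-bis(TBS-oxy)phenyl]-4-oxo-2,3-dihydro-4H-pyran-6-carboxylate, via free hydroxy diketoester 11 (not isolated)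
Conditions: p-TsOH·H2O (0.1 equiv), water-saturated CH2Cl2, 0 °C to rt; pH 7 buffer wash
Reagents that add atoms: none
Why: Acid-catalysed desilylation and cyclodehydration frees the hydroxyl, which adds to the activated C2 keto group (6-exo-trig), and loss of water gives the vinylogous ester, so ring C closes through a new O-C(sp2) bond while the benzylic C-O bond and its (S) centre stay intact.

Step 8
Reactants: 12 (S)-pyranone methyl ester
Product: 14 (S)-2-[3,4-bis(TBS-oxy)phenyl]-4-oxo-2,3-dihydro-4H-pyran-6-carboxylic acid, via trimethylstannyl ester 13 (not isolated)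
Conditions: Me3SnOH (3 equiv), ClCH2CH2Cl, 60 °C; cold 0.5 M HCl wash
Reagents that add atoms: trimethyltin hydroxide, C[Sn](C)(C)O
Why: Trimethyltin hydroxide cleaves the activated ester under nearly neutral conditions, so C3 is not deprotonated and retro-oxa-Michael opening at C2 is avoided, and any stray addition at C6 could only open the C6-O1 bond, which the acid wash would close again.

Step 9
Reactants: 14 (S)-pyranone carboxylic acid
Product: 15 (S)-2-[3,4-bis(TBS-oxy)phenyl]-4-oxo-2,3-dihydro-4H-pyran-6-carbonyl chloride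
Conditions: 1-chloro-N,N,2-trimethylpropenylamine (1.05 equiv), CH2Cl2, 0 °C to rt; concentrate, use crude
Reagents that add atoms: 1-chloro-N,N,2-trimethylpropenylamine, CC(C)=C(Cl)N(C)C
Why: Acid chloride formation with an alpha-chloroenamine releases neither HCl nor base and leaves only an inert amide, which suits the sensitive C2-O1 bond.

Step 10
Reactants: 15 (S)-pyranone carbonyl chloride, 16 (trimethylsilyl)diazomethane
Product: 17 (S)-6-(2-diazoacetyl)-2-[3,4-bis(TBS-oxy)phenyl]-2,3-dihydro-4H-pyran-4-one
Conditions: 16 (2.0 M in hexanes, 1.8 equiv), MeCN/THF (1:1), −10 to 0 °C; concentrate; chromatography on neutral silica, shielded from light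
Reagents that add atoms: none
Why: In this Arndt-Eistert-type acylation the diazo carbon attacks the reactive acyl chloride and chloride then takes the silyl group, so no HCl forms and no amine is needed, while low temperature and the bulk of 16 should hold back dipolar cycloaddition to the trisubstituted C5=C6 bond.

Step 11
Reactants: 18 2,2-dimethylbut-3-enoic acid
Product: 19 ethyl 2,2-dimethylbut-3-enoate
Conditions: EtI (1.3 equiv), K2CO3 (1.5 equiv), DMF, rt; pentane extraction, distillation
Reagents that add atoms: iodoethane, CCI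
Why: Carboxylate O-alkylation (SN2) esterifies the hindered acid without attack at its crowded carbonyl group and without acid that could touch the vinyl group.

Step 12
Reactants: 19 ethyl 2,2-dimethylbut-3-enoate, 20 dibromomethane
Product: 24 (3,3-dimethylpent-4-en-1-ynyloxy)triisopropylsilane, via dibromomethyllithium 21 (not isolated), via lithium dibromoenolate 22 (not isolated), via lithium ynolate 23 (not isolated)
Conditions: 20 (2.2 equiv), lithium 2,2,6,6-tetramethylpiperidide (2.1 equiv, from the amine and n-BuLi), THF, −78 °C; add 19; n-BuLi (4 equiv), −78 °C to rt; TIPSCl (2 equiv), 0 °C to rt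
Reagents that add atoms: triisopropylsilyl chloride (TIPSCl), CC(C)[Si](Cl)(C(C)C)C(C)C
Why: In the Kowalski ynolate formation 21 adds to the ester, the amide base gives enolate 22, bromine-lithium exchange triggers a 1,2-shift of the tert-alkyl group with loss of LiBr to give 23, and the bulky silyl chloride traps 23 on oxygen.

Step 13
Reactants: 17 (S)-6-diazoacetyl dihydropyranone, 24 tert-alkyl siloxyalkyne
Product: 28 (S)-7-O-TIPS-3',4'-di-O-TBS-6-(1,1-dimethylallyl)eriodictyol, via vinylketene 25 (not isolated), via 4-vinylcyclobutenone 26 (not isolated), via dienylketene 27 (not isolated)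
Conditions: 24 (2 equiv), degassed ClCH2CH2Cl (0.1 M), hν (300 nm lamps, Pyrex), rt, until the diazo ketone is consumed; lamp off, 80 °C in the dark
Reagents that add atoms: none
Why: Light expels N2 from 17 and the pyranone C6 carbon shifts to the carbene carbon (Wolff rearrangement, C8-C8a) to give vinylketene 25, whose sp carbon is attacked by the electron-rich alkyne carbon of 24 that carries the tert-alkyl group, and [2+2] closure (C5-C6 and C7-C8) gives the 4-vinylcyclobutenone 26. In the dark at 80 °C 26 opens in a 4-pi electrocyclic step (the former C5-C8 bond breaks) to dienylketene 27, and ring A closes by 6-pi electrocyclisation of the ketene carbon onto the nucleophilic pyranone C5-H carbon (C4a-C5), after which tautomerisation gives the C5 phenol, hydrogen-bonded to the C4 carbonyl. The closest known reaction type is the diazo ketone variant of the Danheiser benzannulation with siloxyalkynes, where cyclic alkenyl diazo ketones and alpha-branched siloxyalkynes are established partners, so the present pair is a more crowded member of a known class. The step needs regioselectivity (tert-alkyl on C6 and not C8, free OH on C5, silyl ether on C7), which the polarity of the ynol ether fixes in the [2+2] event and the single free vinyl terminus fixes in the 6-pi closure. No lasting stereocentre is created (the sp3 carbon of the four-membered ring in 26 becomes C8 of the arene), and C2 should stay (S) because neither acid nor base is present and the light-sensitive flavanone and aryl/vinyl chromophores arise only after the lamp is off. Competing paths look poor: the ketenyl group and the C4 carbonyl sit on opposite sides of the ring double bond so no oxa-6-pi closure can occur, the vinyl group is only one carbon away from the ketene of 27 and cannot reach it, and the crowded, chelated C5-OH should not be acylated by 25.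

Step 14
Reactants: 28 (S)-tris-silylated flavanone
Product: 29 (2S)-6-(1,1-dimethylallyl)eriodictyol, that is (2S)-2-(3,4-dihydroxyphenyl)-5,7-dihydroxy-6-(2-methylbut-3-en-2-yl)-2,3-dihydrochromen-4-one
Conditions: n-Bu4NF (4 equiv), AcOH (5 equiv), THF, 0 °C to rt, under argon; pH 6 buffer work-up
Reagents that add atoms: none
Why: Fluoride cleaves all three aryl silyl ethers while acetic acid protonates each phenoxide as it forms, so no free base can open ring C by a retro-oxa-Michael reaction and no strong acid can add a flanking hydroxyl to the vinyl group.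

## Compound list

1 | 3,4-dihydroxybenzaldehyde | O=Cc1ccc(O)c(O)c1 | starting material
2 | 3,4-bis(TBS-oxy)benzaldehyde | O=Cc1ccc(O[Si](C)(C)C(C)(C)C)c(O[Si](C)(C)C(C)(C)C)c1 | intermediate
3 | 1-(triphenylphosphoranylidene)propan-2-one | CC(=O)C=P(c1ccccc1)(c1ccccc1)c1ccccc1 | starting material
4 | (E)-4-[3,4-bis(TBS-oxy)phenyl]but-3-en-2-one | CC(=O)/C=C/c1ccc(O[Si](C)(C)C(C)(C)C)c(O[Si](C)(C)C(C)(C)C)c1 | intermediate
5 | (S)-4-[3,4-bis(TBS-oxy)phenyl]-4-(pinacolatoboryl)butan-2-one | CC(=O)C[C@@H](c1ccc(O[Si](C)(C)C(C)(C)C)c(O[Si](C)(C)C(C)(C)C)c1)B1OC(C)(C)C(C)(C)O1 | intermediate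
6 | (S)-4-[3,4-bis(TBS-oxy)phenyl]-4-hydroxybutan-2-one | CC(=O)C[C@@H](c1ccc(O[Si](C)(C)C(C)(C)C)c(O[Si](C)(C)C(C)(C)C)c1)O | intermediate
7 | (S)-4-[3,4-bis(TBS-oxy)phenyl]-4-(triethylsilyloxy)butan-2-one | CC(=O)C[C@@H](c1ccc(O[Si](C)(C)C(C)(C)C)c(O[Si](C)(C)C(C)(C)C)c1)O[Si](CC)(CC)CC | intermediate
8 | dimethyl oxalate | COC(=O)C(=O)OC | starting material
9 | methyl-side lithium enolate of 7 (not isolated) | [Li+].C=C([O-])C[C@@H](c1ccc(O[Si](C)(C)C(C)(C)C)c(O[Si](C)(C)C(C)(C)C)c1)O[Si](CC)(CC)CC | intermediate
10 | methyl (S)-6-[3,4-bis(TBS-oxy)phenyl]-2,4-dioxo-6-(triethylsilyloxy)hexanoate | COC(=O)C(=O)CC(=O)C[C@@H](c1ccc(O[Si](C)(C)C(C)(C)C)c(O[Si](C)(C)C(C)(C)C)c1)O[Si](CC)(CC)CC | intermediate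
11 | methyl (S)-6-[3,4-bis(TBS-oxy)phenyl]-6-hydroxy-2,4-dioxohexanoate (not isolated) | COC(=O)C(=O)CC(=O)C[C@@H](c1ccc(O[Si](C)(C)C(C)(C)C)c(O[Si](C)(C)C(C)(C)C)c1)O | intermediate
12 | methyl (S)-2-[3,4-bis(TBS-oxy)phenyl]-4-oxo-2,3-dihydro-4H-pyran-6-carboxylate | COC(=O)C1=CC(=O)C[C@@H](c2ccc(O[Si](C)(C)C(C)(C)C)c(O[Si](C)(C)C(C)(C)C)c2)O1 | intermediate
13 | trimethylstannyl (S)-2-[3,4-bis(TBS-oxy)phenyl]-4-oxo-2,3-dihydro-4H-pyran-6-carboxylate (not isolated) | C[Sn](C)(C)OC(=O)C1=CC(=O)C[C@@H](c2ccc(O[Si](C)(C)C(C)(C)C)c(O[Si](C)(C)C(C)(C)C)c2)O1 | intermediate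
14 | (S)-2-[3,4-bis(TBS-oxy)phenyl]-4-oxo-2,3-dihydro-4H-pyran-6-carboxylic acid | OC(=O)C1=CC(=O)C[C@@H](c2ccc(O[Si](C)(C)C(C)(C)C)c(O[Si](C)(C)C(C)(C)C)c2)O1 | intermediate
15 | (S)-2-[3,4-bis(TBS-oxy)phenyl]-4-oxo-2,3-dihydro-4H-pyran-6-carbonyl chloride | ClC(=O)C1=CC(=O)C[C@@H](c2ccc(O[Si](C)(C)C(C)(C)C)c(O[Si](C)(C)C(C)(C)C)c2)O1 | intermediate
16 | (trimethylsilyl)diazomethane | C[Si](C)(C)C=[N+]=[N-] | starting material
17 | (S)-6-(2-diazoacetyl)-2-[3,4-bis(TBS-oxy)phenyl]-2,3-dihydro-4H-pyran-4-one | [N-]=[N+]=CC(=O)C1=CC(=O)C[C@@H](c2ccc(O[Si](C)(C)C(C)(C)C)c(O[Si](C)(C)C(C)(C)C)c2)O1 | intermediate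
18 | 2,2-dimethylbut-3-enoic acid | C=CC(C)(C)C(=O)O | starting material
19 | ethyl 2,2-dimethylbut-3-enoate | C=CC(C)(C)C(=O)OCC | intermediate
20 | dibromomethane | BrCBr | starting material
21 | dibromomethyllithium (not isolated) | [Li]C(Br)Br | intermediate
22 | lithium 1,1-dibromo-3,3-dimethylpenta-1,4-dien-2-olate (not isolated) | [Li+].C=CC(C)(C)C([O-])=C(Br)Br | intermediate
23 | lithium 3,3-dimethylpent-4-en-1-yn-1-olate (not isolated) | [Li+].C=CC(C)(C)C#C[O-] | intermediate
24 | (3,3-dimethylpent-4-en-1-ynyloxy)triisopropylsilane | C=CC(C)(C)C#CO[Si](C(C)C)(C(C)C)C(C)C | intermediate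
25 | (S)-2-[3,4-bis(TBS-oxy)phenyl]-6-(2-oxoethenyl)-2,3-dihydro-4H-pyran-4-one, vinylketene (not isolated) | O=C=CC1=CC(=O)C[C@@H](c2ccc(O[Si](C)(C)C(C)(C)C)c(O[Si](C)(C)C(C)(C)C)c2)O1 | intermediate
26 | 2-(2-methylbut-3-en-2-yl)-3-(TIPS-oxy)-4-[(S)-2-aryl-4-oxo-2,3-dihydropyran-6-yl]cyclobut-2-enone, either configuration at the ring sp3 carbon (not isolated) | C=CC(C)(C)C1=C(O[Si](C(C)C)(C(C)C)C(C)C)C(C1=O)C2=CC(=O)C[C@@H](c3ccc(O[Si](C)(C)C(C)(C)C)c(O[Si](C)(C)C(C)(C)C)c3)O2 | intermediate
27 | dienylketene with C6 and C8a cis on the C7=C8 bond (not isolated) | C=CC(C)(C)C(=C=O)/C(O[Si](C(C)C)(C(C)C)C(C)C)=C\C1=CC(=O)C[C@@H](c2ccc(O[Si](C)(C)C(C)(C)C)c(O[Si](C)(C)C(C)(C)C)c2)O1 | intermediate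
28 | (S)-7-O-TIPS-3',4'-di-O-TBS-6-(1,1-dimethylallyl)eriodictyol | C=CC(C)(C)c1c(O[Si](C(C)C)(C(C)C)C(C)C)cc2c(c1O)C(=O)C[C@@H](c1ccc(O[Si](C)(C)C(C)(C)C)c(O[Si](C)(C)C(C)(C)C)c1)O2 | intermediate
29 | (2S)-6-(1,1-dimethylallyl)eriodictyol | C=CC(C)(C)c1c(O)cc2c(c1O)C(=O)C[C@@H](c1ccc(O)c(O)c1)O2 | target

## Step count and risks

Total step count: 14. Longest linear sequence: 12 (steps 1 to 10, then 13 and 14). Steps 11 and 12 form the short convergent branch.

**Steps most likely to fail**

**1. Step 13.**
- What may go wrong: capture of the short-lived vinylketene at the crowded alkyne carbon may be too slow. Ketene self-reaction and light-driven decay of the pyranone chromophore could then win. Photochemical opening of the C2-O1 bond would also erode enantiopurity.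
- Fallback: the ketene is made in the dark by dehydrochlorination instead of by light. It sets out from 17, which is homologated by an Arndt-Eistert reaction (AgO2CPh cat., 1,4-dioxane/H2O 9:1, ultrasound, rt, no amine) to (S)-2-{2-[3,4-bis(TBS-oxy)phenyl]-4-oxo-2,3-dihydro-4H-pyran-6-yl}acetic acid F1. Treatment with 1-chloro-N,N,2-trimethylpropenylamine in CH2Cl2 at 0 °C gives (S)-2-{2-[3,4-bis(TBS-oxy)phenyl]-4-oxo-2,3-dihydro-4H-pyran-6-yl}acetyl chloride F2. This is added by syringe pump to 24 (3 equiv) and i-Pr2NEt (1.1 equiv) in toluene at 60 to 80 °C. Dehydrochlorination of acid chlorides followed by [2+2] capture with ynol ethers is known ketene chemistry. The low stationary ketene concentration gives even a slow cycloaddition a chance.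
- Return: the fallback comes back to the route at vinylketene 25 and runs on through 26 and 27 to 28 in the same flask.

**2. Step 10.**
- What may go wrong: 1,3-dipolar cycloaddition of the diazoalkane across the doubly activated C5=C6 double bond may compete with acylation at the acid chloride.
- Fallback: the diazo group is brought in by diazo transfer, so the alkene never meets a diazoalkane. It sets out from 15, which undergoes a Stille ketone synthesis (Me4Sn, PdCl2(PPh3)2 cat., toluene, 60 °C) to (S)-6-acetyl-2-[3,4-bis(TBS-oxy)phenyl]-2,3-dihydro-4H-pyran-4-one F3. LiN(SiMe3)2 (THF, −78 °C) deprotonates the acetyl methyl group, which is more acidic than C3-H of the vinylogous ester. CF3CO2CH2CF3 then gives (S)-1-{2-[3,4-bis(TBS-oxy)phenyl]-4-oxo-2,3-dihydro-4H-pyran-6-yl}-4,4,4-trifluorobutane-1,3-dione F4, which is used crude. Detrifluoroacetylative diazo transfer (MsN3, Et3N, H2O, MeCN, rt) follows; this method was designed for alpha,beta-unsaturated diazo ketones.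
- Return: the fallback comes back to the route at 17.

**3. Step 12.**
- What may go wrong: addition of the thermally fragile dibromomethyllithium to the neopentyl-type ester carbonyl may be slower than decay of the carbenoid.
- Fallback: the ynolate is made by oxidation of an acetylide instead of by a carbenoid 1,2-shift. It sets out from 19, which is reduced (i-Bu2AlH, CH2Cl2, −78 °C) to 2,2-dimethylbut-3-enal F5. The Ohira-Bestmann reagent (K2CO3, MeOH, rt) converts this non-enolisable aldehyde into 3,3-dimethylpent-4-en-1-yne F6, handled as a dried pentane/THF solution because of its volatility. n-BuLi (THF, −78 °C) gives lithium 3,3-dimethylpent-4-en-1-ynide F7, which is oxidised by LiOOt-Bu (from t-BuOOH and LiN(SiMe3)2, −78 to 0 °C).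
- Return: the fallback comes back to the route at ynolate 23, which is silylated with TIPSOTf at −78 °C to give 24.

## Further compounds

F1 | step 13 | (S)-2-{2-[3,4-bis(TBS-oxy)phenyl]-4-oxo-2,3-dihydro-4H-pyran-6-yl}acetic acid | OC(=O)CC1=CC(=O)C[C@@H](c2ccc(O[Si](C)(C)C(C)(C)C)c(O[Si](C)(C)C(C)(C)C)c2)O1
F2 | step 13 | (S)-2-{2-[3,4-bis(TBS-oxy)phenyl]-4-oxo-2,3-dihydro-4H-pyran-6-yl}acetyl chloride | ClC(=O)CC1=CC(=O)C[C@@H](c2ccc(O[Si](C)(C)C(C)(C)C)c(O[Si](C)(C)C(C)(C)C)c2)O1
F3 | step 10 | (S)-6-acetyl-2-[3,4-bis(TBS-oxy)phenyl]-2,3-dihydro-4H-pyran-4-one | CC(=O)C1=CC(=O)C[C@@H](c2ccc(O[Si](C)(C)C(C)(C)C)c(O[Si](C)(C)C(C)(C)C)c2)O1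
F4 | step 10 | (S)-1-{2-[3,4-bis(TBS-oxy)phenyl]-4-oxo-2,3-dihydro-4H-pyran-6-yl}-4,4,4-trifluorobutane-1,3-dione | O=C(CC(=O)C(F)(F)F)C1=CC(=O)C[C@@H](c2ccc(O[Si](C)(C)C(C)(C)C)c(O[Si](C)(C)C(C)(C)C)c2)O1
F5 | step 12 | 2,2-dimethylbut-3-enal | C=CC(C)(C)C=O
F6 | step 12 | 3,3-dimethylpent-4-en-1-yne | C=CC(C)(C)C#C
F7 | step 12 | lithium 3,3-dimethylpent-4-en-1-ynide | [Li]C#CC(C)(C)C=C
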